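The cyclopentane (ring B) is cut between its ring-fusion CH, which carries an ester in the key product, and the methyl-bearing quaternary ring-fusion carbon. That quaternary carbon, with its methyl, its CH2 link to the acetoxy carbon of the seven-membered ring A and its CH2CH2 path through ring B, is C3 of (S)-citronellol with the hydrogen replaced by carbon. A rhodium carbenoid therefore inserts into this tertiary C–H bond with retention, closing ring B and creating the quaternary stereocentre in one operation. The precursor is an acyclic methyl 2-diazo-3-oxooctanoate carrying the 6-methyl stereocentre and an 8-silyloxy group.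

Key step: step 5

Remark: the configurations of citronellol (S), of the diazo keto ester (6S) and of the cyclopentanone (quaternary carbon R) are mutually consistent with retention and with the target; the ester-bearing carbon of 9 is an enolisable centre, drawn as in the target but fixed only in step 8.
Remark: ring A is the seven-membered ring and ring B the cyclopentane; the target is named on the azulene skeleton as (1S,3aR,5S,8aS) with a (2S,4E) side chain.

Step 1
Reactants: 1 (S)-(−)-citronellol
Product: 2 tert-butyl{[(3S)-3,7-dimethyloct-6-en-1-yl]oxy}dimethylsilane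
Conditions: TBSCl, imidazole, CH2Cl2, 0 °C to rt
Reagents that add atoms: tert-butyldimethylsilyl chloride, CC(C)(C)[Si](C)(C)Cl
Why: Routine silylation of a primary alcohol gives an ether that is inert to ozone, chlorite, base and the rhodium carbenoid, and the stereocentre is not touched.

Step 2
Reactants: 2 tert-butyl{[(3S)-3,7-dimethyloct-6-en-1-yl]oxy}dimethylsilane
Product: 4 (4S)-6-[(tert-butyldimethylsilyl)oxy]-4-methylhexanoic acid, via aldehyde 3 (not isolated)
Conditions: O3, MeCN/H2O (9:1), 0 °C; then NaClO2, NaH2PO4, H2O, 0 °C to rt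
Reagents that add atoms: ozone, [O-][O+]=O; sodium chlorite, [Na+].[O-]Cl=O
Why: Ozonolysis in wet acetonitrile lets water trap the carbonyl oxide so the aldehyde forms without a reductant, and chlorite oxidises it in the same flask (Pinnick-type oxidation, with the hydrogen peroxide formed scavenging hypochlorite); the C4 centre is remote from both events.

Step 3
Reactants: 4 (4S)-6-[(tert-butyldimethylsilyl)oxy]-4-methylhexanoic acid; 5 Meldrum's acid
Product: 7 methyl (6S)-8-[(tert-butyldimethylsilyl)oxy]-6-methyl-3-oxooctanoate, via acyl Meldrum's acid 6 (not isolated)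
Conditions: DCC, DMAP, CH2Cl2, 0 °C to rt; filter, aq KHSO4 wash; then MeOH, reflux
Reagents that add atoms: Meldrum's acid (5), CC1(C)OC(=O)CC(=O)O1; methanol, CO
Why: Carbodiimide C-acylation of Meldrum's acid followed by methanolysis with loss of acetone and CO2 is the standard two-carbon homologation of an acid to a β-keto ester; no stereocentre is involved.

Step 4
Reactants: 7 methyl (6S)-8-[(tert-butyldimethylsilyl)oxy]-6-methyl-3-oxooctanoate
Product: 8 methyl (6S)-8-[(tert-butyldimethylsilyl)oxy]-2-diazo-6-methyl-3-oxooctanoate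
Conditions: 4-acetamidobenzenesulfonyl azide, Et3N, MeCN, 0 °C to rt
Reagents that add atoms: 4-acetamidobenzenesulfonyl azide, CC(=O)Nc1ccc(cc1)S(=O)(=O)N=[N+]=[N-]
Why: Regitz diazo transfer to the doubly activated methylene is reliable under mild base, which leaves the silyl ether and the methine stereocentre alone.

Step 5
Reactants: 8 methyl (6S)-8-[(tert-butyldimethylsilyl)oxy]-2-diazo-6-methyl-3-oxooctanoate
Product: 9 methyl (1R,2R)-2-{2-[(tert-butyldimethylsilyl)oxy]ethyl}-2-methyl-5-oxocyclopentane-1-carboxylate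
Conditions: Rh2(OAc)4 (1 mol%), CH2Cl2, rt, slow addition of 8
Reagents that add atoms: none
Why: Rh2(OAc)4 expels N2 from 8 and the electrophilic rhodium carbenoid, which has no hydrogen to shift because it sits between two carbonyl groups, inserts into the C6–H bond in a concerted, asynchronous three-centre transition state in which C–C bond formation and hydride transfer occur on the same face; the closest known reaction type is the dirhodium-catalysed intramolecular 1,5 C–H insertion of α-diazo β-keto esters into tertiary C–H bonds to give 2-oxocyclopentanecarboxylates. Ring B closes in the 1,5 mode (the carbenoid carbon bonds to the carbon four atoms along the chain), the kinetically preferred closure that gives the five-membered ring. The quaternary stereocentre is controlled only by the existing C6 centre, because insertion replaces H by C with retention, so the S centre of citronellol becomes the R quaternary carbon; the ester-bearing carbon forms as an enolisable centre and is not relied upon. The step needs site selectivity for the single methine over the methylene C–H bonds, which the higher electron density of the tertiary C–H, the five-membered-ring preference and the 1,7 distance of the silyl-protected OCH2 group should secure, while slow addition suppresses carbene dimerisation.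

Step 6
Reactants: 9 methyl (1R,2R)-2-{2-[(tert-butyldimethylsilyl)oxy]ethyl}-2-methyl-5-oxocyclopentane-1-carboxylate
Product: 10 methyl (5R)-5-{2-[(tert-butyldimethylsilyl)oxy]ethyl}-5-methyl-2-{[(trifluoromethyl)sulfonyl]oxy}cyclopent-1-ene-1-carboxylate
Conditions: NaH, THF, 0 °C; then PhNTf2, 0 °C to rt
Reagents that add atoms: N-phenylbis(trifluoromethanesulfonimide), O=S(=O)(N(c1ccccc1)S(=O)(=O)C(F)(F)F)C(F)(F)F
Why: O-sulfonylation of the sodium enolate of the β-keto ester gives the conjugated enol triflate, which erases the labile ester-bearing centre and leaves the quaternary centre untouched.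

Step 7
Reactants: 10 methyl (5R)-5-{2-[(tert-butyldimethylsilyl)oxy]ethyl}-5-methyl-2-{[(trifluoromethyl)sulfonyl]oxy}cyclopent-1-ene-1-carboxylate; 11 tributyl(1-ethoxyvinyl)stannane
Product: 14 methyl (5R)-2-acetyl-5-(2-hydroxyethyl)-5-methylcyclopent-1-ene-1-carboxylate, via dienyl ether 12 (not isolated), via silyl ether ketone 13 (not isolated)
Conditions: Pd(PPh3)4 (5 mol%), LiCl, THF, reflux; then 1 M aq HCl, THF, rt; 14 used at once
Reagents that add atoms: tributyl(1-ethoxyvinyl)stannane (11), CCCC[Sn](CCCC)(CCCC)C(=C)OCC; water, O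
Why: Stille coupling of the vinyl triflate with the α-ethoxyvinyl stannane (an acetyl anion equivalent) followed by acid hydrolysis of the enol ether, which also cleaves the primary silyl ether, delivers the acetyl group and frees the hydroxyl needed to direct step 8; the hindered conjugated ester should resist lactonisation during the short acid treatment.

Step 8
Reactants: 14 methyl (5R)-2-acetyl-5-(2-hydroxyethyl)-5-methylcyclopent-1-ene-1-carboxylate
Product: 15 methyl (1S,2R,5S)-5-acetyl-2-(2-hydroxyethyl)-2-methylcyclopentane-1-carboxylate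
Conditions: [Ir(cod)(PCy3)(py)]PF6 (10 mol%), H2 (50 bar), CH2Cl2, rt
Reagents that add atoms: none
Why: In this hydroxyl-directed homogeneous hydrogenation the primary hydroxyl of the arm binds the cationic iridium centre and both hydrogens are delivered to the tetrasubstituted alkene from the face of that arm, which sets the two new ring stereocentres with their hydrogens cis to each other and to the arm and trans to the methyl group.

Step 9
Reactants: 15 methyl (1S,2R,5S)-5-acetyl-2-(2-hydroxyethyl)-2-methylcyclopentane-1-carboxylate; 16 allylmagnesium bromide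
Product: 18 (3S,3aS,6R,6aS)-6-(2-hydroxyethyl)-3,6-dimethyl-3-(prop-2-en-1-yl)hexahydro-1H-cyclopenta[c]furan-1-one, via hydroxy ester 17 (not isolated)
Conditions: allylMgBr (2.1 equiv), THF, −78 °C; aq NH4Cl; then PPTS (cat.), CH2Cl2, rt
Reagents that add atoms: allylmagnesium bromide (16), C=CC[Mg]Br
Why: The Grignard reagent adds to the ketone far faster than to the ester at −78 °C, anti to the ester-bearing ring carbon of the reactive rotamer (Felkin–Anh control, the sense known for additions to 17-acetyl steroids), which sets the S carbinol, and the tertiary alcohol then closes the cis-fused γ-lactone onto the neighbouring ester, masking both groups.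

Step 10
Reactants: 18 (3S,3aS,6R,6aS)-6-(2-hydroxyethyl)-3,6-dimethyl-3-(prop-2-en-1-yl)hexahydro-1H-cyclopenta[c]furan-1-one; 19 2-methylbut-3-en-2-ol
Product: 20 (3S,3aS,6R,6aS)-3-[(2E)-4-hydroxy-4-methylpent-2-en-1-yl]-6-(2-hydroxyethyl)-3,6-dimethylhexahydro-1H-cyclopenta[c]furan-1-one
Conditions: 19 (10 equiv), second-generation Grubbs catalyst (5 mol%), CH2Cl2, 40 °C
Reagents that add atoms: 2-methylbut-3-en-2-ol (19), CC(C)(O)C=C
Why: Cross-metathesis of the terminal alkene with the hindered tertiary allylic alcohol, which homodimerises slowly, should give the E alkene for steric reasons and completes the side chain while the molecule holds no other alkene.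

Step 11
Reactants: 20 (3S,3aS,6R,6aS)-3-[(2E)-4-hydroxy-4-methylpent-2-en-1-yl]-6-(2-hydroxyethyl)-3,6-dimethylhexahydro-1H-cyclopenta[c]furan-1-one
Product: 21 (3S,3aS,6R,6aS)-3-[(2E)-4-hydroxy-4-methylpent-2-en-1-yl]-6-(2-hydroxyethyl)-3,6-dimethylhexahydro-1H-cyclopenta[c]furan-1-ol (lactol, both anomers)
Conditions: i-Bu2AlH (3.3 equiv), CH2Cl2, −78 °C; Rochelle salt
Reagents that add atoms: none
Why: Half-reduction of a γ-lactone by i-Bu2AlH stops at the aluminium hemiacetal at −78 °C and gives the lactol on work-up; two extra equivalents are consumed by the free hydroxyl groups and no skeletal stereocentre changes.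

Step 12
Reactants: 21 (3S,3aS,6R,6aS)-3-[(2E)-4-hydroxy-4-methylpent-2-en-1-yl]-6-(2-hydroxyethyl)-3,6-dimethylhexahydro-1H-cyclopenta[c]furan-1-ol
Product: 22 (2S,4E)-2-[(1S,2S,3R)-2-ethenyl-3-(2-hydroxyethyl)-3-methylcyclopentyl]-6-methylhept-4-ene-2,6-diol
Conditions: Ph3PCH3Br, KOtBu (excess), THF, 0 °C to rt
Reagents that add atoms: methylenetriphenylphosphorane, C=P(c1ccccc1)(c1ccccc1)c1ccccc1 (from methyltriphenylphosphonium bromide, C[P+](c1ccccc1)(c1ccccc1)c1ccccc1.[Br-])
Why: Wittig methylenation captures the hydroxy aldehyde tautomer of the lactol as fast as it is unmasked, which protects the adjacent ring-fusion centre from epimerisation, and the vinyl product holds no Michael acceptor onto which the liberated tertiary alcohol could cyclise.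

Step 13
Reactants: 22 (2S,4E)-2-[(1S,2S,3R)-2-ethenyl-3-(2-hydroxyethyl)-3-methylcyclopentyl]-6-methylhept-4-ene-2,6-diol; 23 2-bromopropene
Product: 25 (2S,4E)-2-[(1S,2S,3R)-3-(2-hydroxyethyl)-3-methyl-2-(3-methylbut-3-en-1-yl)cyclopentyl]-6-methylhept-4-ene-2,6-diol, via alkylborane 24 (not isolated)
Conditions: 9-BBN-H (4 equiv), THF, 0 °C to rt; then 23, PdCl2(dppf) (5 mol%), 3 M aq NaOH, THF, 45 °C
Reagents that add atoms: 2-bromopropene (23), CC(Br)=C
Why: 9-BBN-H hydroborates the only monosubstituted alkene at its terminus (the internal E alkene beside a quaternary carbon is far slower), and B-alkyl Suzuki–Miyaura coupling with 2-bromopropene then turns the former ester carbon into a ring A methylene and appends the 2-propenyl unit.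

Step 14
Reactants: 25 (2S,4E)-2-[(1S,2S,3R)-3-(2-hydroxyethyl)-3-methyl-2-(3-methylbut-3-en-1-yl)cyclopentyl]-6-methylhept-4-ene-2,6-diol
Product: 26 2-{(1R,2S,3S)-3-[(2S,4E)-2,6-dihydroxy-6-methylhept-4-en-2-yl]-1-methyl-2-(3-methylbut-3-en-1-yl)cyclopentyl}acetaldehyde
Conditions: TEMPO (10 mol%), PhI(OAc)2 (1.2 equiv), CH2Cl2, rt
Reagents that add atoms: none
Why: The oxoammonium oxidation (TEMPO with PhI(OAc)2) is selective for the primary alcohol, leaves both tertiary alcohols and the alkenes alone and stops at the aldehyde.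

Step 15
Reactants: 26 2-{(1R,2S,3S)-3-[(2S,4E)-2,6-dihydroxy-6-methylhept-4-en-2-yl]-1-methyl-2-(3-methylbut-3-en-1-yl)cyclopentyl}acetaldehyde
Product: 27 (2S,4E)-6-methyl-2-[(1S,2S,3R)-3-methyl-2-(3-methylbut-3-en-1-yl)-3-(prop-2-en-1-yl)cyclopentyl]hept-4-ene-2,6-diol
Conditions: Ph3PCH3Br, KOtBu, THF, 0 °C
Reagents that add atoms: methylenetriphenylphosphorane, C=P(c1ccccc1)(c1ccccc1)c1ccccc1 (from methyltriphenylphosphonium bromide, C[P+](c1ccccc1)(c1ccccc1)c1ccccc1.[Br-])
Why: Wittig methylenation turns the aldehyde, whose α-carbon is a CH2 on the quaternary centre and so cannot epimerise, into the allyl group needed for ring closure.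

Step 16
Reactants: 27 (2S,4E)-6-methyl-2-[(1S,2S,3R)-3-methyl-2-(3-methylbut-3-en-1-yl)-3-(prop-2-en-1-yl)cyclopentyl]hept-4-ene-2,6-diol
Product: 28 (2S,4E)-2-[(1S,3aR,8aS)-3a,6-dimethyl-1,2,3,3a,4,7,8,8a-octahydroazulen-1-yl]-6-methylhept-4-ene-2,6-diol
Conditions: second-generation Grubbs catalyst (5 mol%), CH2Cl2 (2 mM), 40 °C
Reagents that add atoms: none
Why: Ring-closing metathesis between the allyl group and the 1,1-disubstituted alkene closes the seven-membered ring A as a trisubstituted cycloheptene with loss of ethylene; the trans ring fusion is already fixed by step 8 and the hindered internal side-chain alkene is a poor metathesis partner.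

Step 17
Reactants: 28 (2S,4E)-2-[(1S,3aR,8aS)-3a,6-dimethyl-1,2,3,3a,4,7,8,8a-octahydroazulen-1-yl]-6-methylhept-4-ene-2,6-diol
Product: 29 (2S,4E)-2-[(1S,3aR,5S,6R,8aS)-5,6-epoxy-3a,6-dimethyldecahydroazulen-1-yl]-6-methylhept-4-ene-2,6-diol
Conditions: mCPBA (1.05 equiv), NaHCO3, CH2Cl2, −20 °C
Reagents that add atoms: 3-chloroperbenzoic acid, O=C(OO)c1cccc(Cl)c1
Why: In this Prilezhaev epoxidation the electron-rich trisubstituted ring alkene should react faster than the disubstituted side-chain alkene, and the peracid should approach ring A anti to the axial angular methyl group (cis to the ring-fusion hydrogen), which sets both epoxide carbons.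

Step 18
Reactants: 29 (2S,4E)-2-[(1S,3aR,5S,6R,8aS)-5,6-epoxy-3a,6-dimethyldecahydroazulen-1-yl]-6-methylhept-4-ene-2,6-diol
Product: 30 (2S,4E)-2-[(1S,3aR,5S,8aS)-5-hydroxy-3a-methyl-6-methylidenedecahydroazulen-1-yl]-6-methylhept-4-ene-2,6-diol
Conditions: Et2AlCl, lithium 2,2,6,6-tetramethylpiperidide (from the amine and n-BuLi; 6 equiv of the aluminium amide), toluene, 0 °C; Rochelle salt
Reagents that add atoms: none
Why: In this aluminium amide-mediated epoxide-to-allylic-alcohol isomerisation the aluminium binds the epoxide oxygen and the hindered amide removes a proton from the unhindered methyl group in a syn elimination, which opens the C–O bond at the tertiary carbon and gives the exocyclic methylene and the secondary alcohol with the oxygen configuration of the epoxide retained.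

Step 19
Reactants: 30 (2S,4E)-2-[(1S,3aR,5S,8aS)-5-hydroxy-3a-methyl-6-methylidenedecahydroazulen-1-yl]-6-methylhept-4-ene-2,6-diol
Product: 31 (1S,3aR,5S,8aS)-1-[(2S,4E)-2,6-dihydroxy-6-methylhept-4-en-2-yl]-3a-methyl-6-methylidenedecahydroazulen-5-yl acetate (CNP0290154.1)
Conditions: Ac2O (1.2 equiv), pyridine, DMAP (5 mol%), CH2Cl2, 0 °C
Reagents that add atoms: acetic anhydride, CC(=O)OC(C)=O
Why: Acylation takes place at the secondary allylic alcohol only, since the two tertiary alcohols do not react under these mild conditions, and the carbinol configuration is retained.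

Compound list
1 | (S)-(−)-citronellol, (3S)-3,7-dimethyloct-6-en-1-ol | OCC[C@@H](C)CCC=C(C)C | starting material
2 | tert-butyl{[(3S)-3,7-dimethyloct-6-en-1-yl]oxy}dimethylsilane | CC(C)(C)[Si](C)(C)OCC[C@@H](C)CCC=C(C)C | intermediate
3 | (4S)-6-[(tert-butyldimethylsilyl)oxy]-4-methylhexanal | CC(C)(C)[Si](C)(C)OCC[C@@H](C)CCC=O | intermediate
4 | (4S)-6-[(tert-butyldimethylsilyl)oxy]-4-methylhexanoic acid | CC(C)(C)[Si](C)(C)OCC[C@@H](C)CCC(=O)O | intermediate
5 | Meldrum's acid, 2,2-dimethyl-1,3-dioxane-4,6-dione | CC1(C)OC(=O)CC(=O)O1 | starting material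
6 | 5-{(4S)-6-[(tert-butyldimethylsilyl)oxy]-1-hydroxy-4-methylhexylidene}-2,2-dimethyl-1,3-dioxane-4,6-dione | CC(C)(C)[Si](C)(C)OCC[C@@H](C)CCC(O)=C1C(=O)OC(C)(C)OC1=O | intermediate
7 | methyl (6S)-8-[(tert-butyldimethylsilyl)oxy]-6-methyl-3-oxooctanoate | COC(=O)CC(=O)CC[C@H](C)CCO[Si](C)(C)C(C)(C)C | intermediate
8 | methyl (6S)-8-[(tert-butyldimethylsilyl)oxy]-2-diazo-6-methyl-3-oxooctanoate | COC(=O)C(=[N+]=[N-])C(=O)CC[C@H](C)CCO[Si](C)(C)C(C)(C)C | intermediate
9 | methyl (1R,2R)-2-{2-[(tert-butyldimethylsilyl)oxy]ethyl}-2-methyl-5-oxocyclopentane-1-carboxylate | COC(=O)[C@H]1C(=O)CC[C@]1(C)CCO[Si](C)(C)C(C)(C)C | intermediate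
10 | methyl (5R)-5-{2-[(tert-butyldimethylsilyl)oxy]ethyl}-5-methyl-2-{[(trifluoromethyl)sulfonyl]oxy}cyclopent-1-ene-1-carboxylate | COC(=O)C1=C(OS(=O)(=O)C(F)(F)F)CC[C@]1(C)CCO[Si](C)(C)C(C)(C)C | intermediate
11 | tributyl(1-ethoxyvinyl)stannane | CCCC[Sn](CCCC)(CCCC)C(=C)OCC | starting material
12 | methyl (5R)-5-{2-[(tert-butyldimethylsilyl)oxy]ethyl}-2-(1-ethoxyethenyl)-5-methylcyclopent-1-ene-1-carboxylate | COC(=O)C1=C(C(=C)OCC)CC[C@]1(C)CCO[Si](C)(C)C(C)(C)C | intermediate
13 | methyl (5R)-2-acetyl-5-{2-[(tert-butyldimethylsilyl)oxy]ethyl}-5-methylcyclopent-1-ene-1-carboxylate | COC(=O)C1=C(C(C)=O)CC[C@]1(C)CCO[Si](C)(C)C(C)(C)C | intermediate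
14 | methyl (5R)-2-acetyl-5-(2-hydroxyethyl)-5-methylcyclopent-1-ene-1-carboxylate | COC(=O)C1=C(C(C)=O)CC[C@]1(C)CCO | intermediate
15 | methyl (1S,2R,5S)-5-acetyl-2-(2-hydroxyethyl)-2-methylcyclopentane-1-carboxylate | COC(=O)[C@H]1[C@@H](C(C)=O)CC[C@]1(C)CCO | intermediate
16 | allylmagnesium bromide | C=CC[Mg]Br | starting material
17 | methyl (1S,2R,5S)-2-(2-hydroxyethyl)-5-[(2S)-2-hydroxypent-4-en-2-yl]-2-methylcyclopentane-1-carboxylate | COC(=O)[C@H]1[C@@H]([C@@](C)(O)CC=C)CC[C@]1(C)CCO | intermediate
18 | (3S,3aS,6R,6aS)-6-(2-hydroxyethyl)-3,6-dimethyl-3-(prop-2-en-1-yl)hexahydro-1H-cyclopenta[c]furan-1-one | O=C1[C@H]2[C@@H]([C@@](C)(O1)CC=C)CC[C@]2(C)CCO | intermediate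
19 | 2-methylbut-3-en-2-ol | CC(C)(O)C=C | starting material
20 | (3S,3aS,6R,6aS)-3-[(2E)-4-hydroxy-4-methylpent-2-en-1-yl]-6-(2-hydroxyethyl)-3,6-dimethylhexahydro-1H-cyclopenta[c]furan-1-one | O=C1[C@H]2[C@@H]([C@@](C)(O1)C/C=C/C(C)(C)O)CC[C@]2(C)CCO | intermediate
21 | (3S,3aS,6R,6aS)-3-[(2E)-4-hydroxy-4-methylpent-2-en-1-yl]-6-(2-hydroxyethyl)-3,6-dimethylhexahydro-1H-cyclopenta[c]furan-1-ol (lactol, both anomers) | OC1[C@H]2[C@@H]([C@@](C)(O1)C/C=C/C(C)(C)O)CC[C@]2(C)CCO | intermediate
22 | (2S,4E)-2-[(1S,2S,3R)-2-ethenyl-3-(2-hydroxyethyl)-3-methylcyclopentyl]-6-methylhept-4-ene-2,6-diol | C=C[C@H]1[C@@H]([C@@](C)(O)C/C=C/C(C)(C)O)CC[C@]1(C)CCO | intermediate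
23 | 2-bromopropene | CC(Br)=C | starting material
24 | (2S,4E)-2-{(1S,2S,3R)-2-[2-(9-borabicyclo[3.3.1]nonan-9-yl)ethyl]-3-(2-hydroxyethyl)-3-methylcyclopentyl}-6-methylhept-4-ene-2,6-diol (hydroxyl groups partly as borinates) | C1CCC2CCCC1B2CC[C@H]1[C@@H]([C@@](C)(O)C/C=C/C(C)(C)O)CC[C@]1(C)CCO | intermediate
25 | (2S,4E)-2-[(1S,2S,3R)-3-(2-hydroxyethyl)-3-methyl-2-(3-methylbut-3-en-1-yl)cyclopentyl]-6-methylhept-4-ene-2,6-diol | C=C(C)CC[C@H]1[C@@H]([C@@](C)(O)C/C=C/C(C)(C)O)CC[C@]1(C)CCO | intermediate
26 | 2-{(1R,2S,3S)-3-[(2S,4E)-2,6-dihydroxy-6-methylhept-4-en-2-yl]-1-methyl-2-(3-methylbut-3-en-1-yl)cyclopentyl}acetaldehyde | C=C(C)CC[C@H]1[C@@H]([C@@](C)(O)C/C=C/C(C)(C)O)CC[C@]1(C)CC=O | intermediate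
27 | (2S,4E)-6-methyl-2-[(1S,2S,3R)-3-methyl-2-(3-methylbut-3-en-1-yl)-3-(prop-2-en-1-yl)cyclopentyl]hept-4-ene-2,6-diol | C=C(C)CC[C@H]1[C@@H]([C@@](C)(O)C/C=C/C(C)(C)O)CC[C@]1(C)CC=C | intermediate
28 | (2S,4E)-2-[(1S,3aR,8aS)-3a,6-dimethyl-1,2,3,3a,4,7,8,8a-octahydroazulen-1-yl]-6-methylhept-4-ene-2,6-diol | CC=1CC[C@H]2[C@@H]([C@@](C)(O)C/C=C/C(C)(C)O)CC[C@]2(C)CC=1 | intermediate
29 | (2S,4E)-2-[(1S,3aR,5S,6R,8aS)-5,6-epoxy-3a,6-dimethyldecahydroazulen-1-yl]-6-methylhept-4-ene-2,6-diol | C[C@@]12CC[C@H]3[C@@H]([C@@](C)(O)C/C=C/C(C)(C)O)CC[C@]3(C)C[C@@H]1O2 | intermediate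
30 | (2S,4E)-2-[(1S,3aR,5S,8aS)-5-hydroxy-3a-methyl-6-methylidenedecahydroazulen-1-yl]-6-methylhept-4-ene-2,6-diol | C=C1CC[C@H]2[C@@H]([C@@](C)(O)C/C=C/C(C)(C)O)CC[C@]2(C)C[C@@H]1O | intermediate
31 | (1S,3aR,5S,8aS)-1-[(2S,4E)-2,6-dihydroxy-6-methylhept-4-en-2-yl]-3a-methyl-6-methylidenedecahydroazulen-5-yl acetate (CNP0290154.1) | C=C1CC[C@H]2[C@@H]([C@@](C)(O)C/C=C/C(C)(C)O)CC[C@]2(C)C[C@@H]1OC(C)=O | target

Total step count: 19. Longest linear sequence: 19 steps, from 1 to 31.

Steps most likely to fail

Step 8. The remote primary hydroxyl may bind the cationic iridium too weakly to steer hydrogen onto the tetrasubstituted, electron-poor alkene, so turnover or facial selectivity may be poor. The freed alcohol may also cyclise onto the unsaturated ester before reduction. The fallback sets out from 13, isolated by limiting the acid treatment of step 7 to hydrolysis of the enol ether with oxalic acid, and comes back at 15. It replaces the remote director by an allylic one whose configuration is set by a reagent. CBS reduction of the ketone with BH3·SMe2 and the (S)-oxazaborolidine should give methyl (5R)-5-{2-[(tert-butyldimethylsilyl)oxy]ethyl}-2-[(1R)-1-hydroxyethyl]-5-methylcyclopent-1-ene-1-carboxylate F1. In F1 the carbinol hydrogen eclipses the ring alkene to avoid allylic 1,3-strain against the ester, which places the hydroxyl on the face of the silyloxyethyl arm. Hydrogenation with the same iridium catalyst, now directed by the allylic hydroxyl, should therefore give methyl (1S,2R,5S)-2-{2-[(tert-butyldimethylsilyl)oxy]ethyl}-5-[(1R)-1-hydroxyethyl]-2-methylcyclopentane-1-carboxylate F2. F2 is oxidised at once with Dess–Martin periodinane, before the hydroxy ester can lactonise, to methyl (1S,2R,5S)-5-acetyl-2-{2-[(tert-butyldimethylsilyl)oxy]ethyl}-2-methylcyclopentane-1-carboxylate F3, and HF·pyridine then removes the silyl group to give 15.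

Step 9. The very fast allyl Grignard addition may discriminate poorly between the two faces of the ketone, and some enolisation next to the ketone or attack at the ester may occur. The fallback sets out from 15 and comes back at 18. Stereocontrol is moved from the substrate to a catalyst: enantioselective allylboration of the methyl ketone with allyldiisopropoxyborane and a chiral 3,3'-dibromo-BINOL, using the catalyst enantiomer that delivers allyl to the face leading to the S carbinol. This gives hydroxy ester 17 under neutral, non-basic conditions, and 17 is lactonised with PPTS to 18; the fallback makes no new compound (F0).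

Step 17. The seven-membered ring is conformationally mobile, so the facial selectivity of the epoxidation may be poor, and some epoxidation of the side-chain alkene may compete. The fallback sets out from 28 and comes back at 31. It makes the outcome independent of the epoxide face. Any (2S,4E)-2-[(1S,3aR,5R,6S,8aS)-5,6-epoxy-3a,6-dimethyldecahydroazulen-1-yl]-6-methylhept-4-ene-2,6-diol F4 formed beside 29 is isomerised under the conditions of step 18 to (2S,4E)-2-[(1S,3aR,5R,8aS)-5-hydroxy-3a-methyl-6-methylidenedecahydroazulen-1-yl]-6-methylhept-4-ene-2,6-diol F5. F5 is then esterified with inversion under Mitsunobu conditions (PPh3, DIAD, AcOH, THF, 0 °C), in which the tertiary alcohols do not take part, to give 31 directly. The 5S alcohol 30 thus reaches the target by acetylation with retention and the 5R alcohol by inversion.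

Further compounds
F1 | step 8 | methyl (5R)-5-{2-[(tert-butyldimethylsilyl)oxy]ethyl}-2-[(1R)-1-hydroxyethyl]-5-methylcyclopent-1-ene-1-carboxylate | COC(=O)C1=C([C@@H](C)O)CC[C@]1(C)CCO[Si](C)(C)C(C)(C)C
F2 | step 8 | methyl (1S,2R,5S)-2-{2-[(tert-butyldimethylsilyl)oxy]ethyl}-5-[(1R)-1-hydroxyethyl]-2-methylcyclopentane-1-carboxylate | COC(=O)[C@H]1[C@@H]([C@@H](C)O)CC[C@]1(C)CCO[Si](C)(C)C(C)(C)C
F3 | step 8 | methyl (1S,2R,5S)-5-acetyl-2-{2-[(tert-butyldimethylsilyl)oxy]ethyl}-2-methylcyclopentane-1-carboxylate | COC(=O)[C@H]1[C@@H](C(C)=O)CC[C@]1(C)CCO[Si](C)(C)C(C)(C)C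
F0 | step 9 | none | none
F4 | step 17 | (2S,4E)-2-[(1S,3aR,5R,6S,8aS)-5,6-epoxy-3a,6-dimethyldecahydroazulen-1-yl]-6-methylhept-4-ene-2,6-diol | C[C@]12CC[C@H]3[C@@H]([C@@](C)(O)C/C=C/C(C)(C)O)CC[C@]3(C)C[C@H]1O2
F5 | step 17 | (2S,4E)-2-[(1S,3aR,5R,8aS)-5-hydroxy-3a-methyl-6-methylidenedecahydroazulen-1-yl]-6-methylhept-4-ene-2,6-diol | C=C1CC[C@H]2[C@@H]([C@@](C)(O)C/C=C/C(C)(C)O)CC[C@]2(C)C[C@H]1O
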